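**Plan**
1. Numbering (elemane): ring B = C5–C10; C10 carries vinyl C1=C2 and C14H2OAc; C5 carries C4(=C15H2)–C3HO; the lactone is C6–O–C12(=O)–C11(=C13H2)–C7; C8 carries the ester. β = face of C14 and C11, α = the other face.
2. Retrosynthesis: the C8 ester, C15 and the C3 aldehyde go first and C14–O is rejoined to C3 as a tetrahydropyran (ring A); the lactone is cut into a C11 alkenyl triflate, CO and C6–OH; C6–O goes back to the C5=C6 alkene and C8–O to C8–Si; last, C9–C10 and C7–C8 of ring B are cut together.
3. Enabling feature: the C8 oxygen sits next to C7, whose side-chain carbon C11 can carry an oxygen, so a C11–O–SiMe2–C8 bridge ties a vinyl group (C8=C9) to the diene C7=C6–C5=C10; C5=C10 lies in a dihydropyran whose ring oxygen is the later acetate oxygen, which fixes the geometry at C10.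
4. Forward: dihydropyranyl triflate + (R)-butenol boronate → dienol → vinylsilyl ether → intramolecular Diels–Alder (ring B and an oxasilolane) → LiAlH4 → hydroboration (C6–B) → C10 vinyl and C11 enol triflate → C6–OH → carbonylative lactone → ring A opened → C8–OH → ester, aldehyde, methylene, desilylation.
5. Stereochemistry: the only imported centre is C11 of (R)-but-3-yn-2-ol; it steers the cycloaddition (C7, C8, C10) and is then oxidised away; C5 and C6 come from a syn hydroboration on the α face; C8–Si becomes C8–O with retention.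
6. The oxygens on C11, C6 and C8 are kept apart as C–O, C–B and C–Si and unveiled in that order, so ring B needs no hydroxyl protecting group.

Key step: step 5

Remark: compounds 1, 3 and 19 and all reagents are taken to be commercially available.

Step 1
Reactants: 1 methyl 4-oxotetrahydro-2H-pyran-3-carboxylate
Product: 2 methyl 4-{[(trifluoromethyl)sulfonyl]oxy}-5,6-dihydro-2H-pyran-3-carboxylate
Conditions: iPr2NEt, Tf2O, CH2Cl2, −78 °C
Reagents that add atoms: trifluoromethanesulfonic anhydride, O=S(=O)(OS(=O)(=O)C(F)(F)F)C(F)(F)F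
Why: O-sulfonylation of the enolised cyclic β-keto ester (enol triflate formation) gives the future C5=C10 alkene inside a ring that already holds C14–O and C3–O, so its geometry is not in question.

Step 2
Reactants: 3 (R)-but-3-yn-2-ol
Product: 4 (2R,3E)-4-(4,4,5,5-tetramethyl-1,3,2-dioxaborolan-2-yl)but-3-en-2-ol
Conditions: B2pin2, CuCl (5 mol %), Xantphos (6 mol %), NaOtBu (10 mol %), MeOH (2 equiv), THF, rt
Reagents that add atoms: bis(pinacolato)diboron, CC1(C)OB(OC1(C)C)B1OC(C)(C)C(C)(C)O1
Why: copper-catalysed borylcupration and protonation (formal anti-Markovnikov syn hydroboration of a terminal alkyne) should give the (E)-alkenylboronate without touching the carbinol centre.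

Step 3
Reactants: 2 enol triflate; 4 alkenylboronate
Product: 5 methyl 4-[(1E,3R)-3-hydroxybut-1-en-1-yl]-5,6-dihydro-2H-pyran-3-carboxylate
Conditions: Pd(dppf)Cl2 (5 mol %), K3PO4, 1,4-dioxane/H2O, 60 °C
Reagents that add atoms: none
Why: Suzuki–Miyaura coupling of an alkenyl triflate with an alkenylboronate proceeds with retention at both partners and builds the diene C7=C6–C5=C10 with the E C6=C7 bond.

Step 4
Reactants: 5 dienol
Product: 6 methyl 4-[(1E,3R)-3-{[ethenyl(dimethyl)silyl]oxy}but-1-en-1-yl]-5,6-dihydro-2H-pyran-3-carboxylate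
Conditions: ClSiMe2CH=CH2, Et3N, DMAP (cat.), CH2Cl2, 0 °C
Reagents that add atoms: chloro(dimethyl)vinylsilane, C=C[Si](C)(C)Cl
Why: silylation of the secondary allylic alcohol with a chlorosilane puts the vinyl dienophile on a removable three-atom silicon tether.

Step 5
Reactants: 6 vinylsilyl ether
Product: 7 tricyclic cycloadduct (ring A + ring B + trans-fused 1,2-oxasilolane)
Conditions: toluene (0.01 M), BHT (cat.), 180 °C, sealed tube
Reagents that add atoms: none
Why: A thermal, concerted, suprafacial [4+2] cycloaddition (intramolecular Diels–Alder reaction of a 1,3,8-nonatriene analogue) joins the diene C7=C6–C5=C10 to the silicon-bound vinyl group and forms C7–C8 and C9–C10; the closest known reaction type is the temporary-silicon-tethered intramolecular Diels–Alder reaction of dienyl vinylsilyl ethers. Ring B closes as the six-membered cycloaddition ring and the 1,2-oxasilolane closes in the fused mode, the three-atom tether C11–O–Si forcing C8 and not C9 onto C7, so the regiochemistry rests on the tether and not on the weak electronic bias of the partners. C10 is set by the diene geometry locked in the dihydropyran ring (C14 outside, ester inside) and C7 by the E C6=C7 bond, so C14 and C11 should end up cis (both β). C8 is set by the anti (tether-exo) transition state, which should give the trans ring fusion with silicon α. The absolute sense comes from C11: with its hydrogen eclipsing C6–H and its methyl group turned away from the diene (A(1,3) strain), the tether oxygen can deliver the vinyl group to one diene face only. The step needs ring-fusion and facial selectivity, both resting on the short tether and the allylic stereocentre, and a [1,5]-hydrogen shift is excluded because the inside substituent on C10 is an ester without hydrogen.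

Step 6
Reactants: 7 cycloadduct
Product: 8 diol with 8α-SiMe2H
Conditions: LiAlH4, THF, 0 °C → rt; aqueous KNaC4H4O6 work-up
Reagents that add atoms: none
Why: hydride reduction turns the hindered ester into the C1 primary alcohol and, as with alkoxysilanes in general, cleaves Si–O to a hydrosilane, which frees O11 while C8 stays masked as C–SiMe2H.

Step 7
Reactants: 8 diol
Product: 10 6α-pinacolboronate diol, via tris(dihydroboryl) adduct 9 (not isolated)
Conditions: BH3·THF (4 equiv), THF, 0 °C → rt; then pinacol, rt; aqueous work-up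
Reagents that add atoms: borane–tetrahydrofuran, [BH3-][O+]1CCCC1; pinacol, CC(C)(O)C(C)(C)O
Why: hydroboration (syn addition, boron to the less substituted C6) should occur on the α face, anti to the pseudoaxial C14 on the allylic carbon C10 in the half-chair held by the trans-diequatorial C7/C8 groups, which sets H5 α and C6–B α, and pinacol turns the borane into a boronic ester that survives the next oxidations.

Step 8
Reactants: 10 boronate diol
Product: 11 keto aldehyde (10α-CHO and 7β-acetyl)
Conditions: Dess–Martin periodinane, CH2Cl2, 0 °C → rt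
Reagents that add atoms: none
Why: Dess–Martin oxidation converts both free alcohols, giving the non-enolisable C1 aldehyde and the C11 methyl ketone and so erasing the temporary C11 stereocentre, while C–B and Si–H bonds are not attacked.

Step 9
Reactants: 11 keto aldehyde
Product: 12 10α-vinyl methyl ketone
Conditions: Ph3PCH3Br, KN(SiMe3)2 (1.1 equiv of ylide), THF, −78 → −20 °C
Reagents that add atoms: methyltriphenylphosphonium bromide, C[P+](c1ccccc1)(c1ccccc1)c1ccccc1.[Br-]
Why: Wittig methylenation with one equivalent of ylide at low temperature should take the aldehyde in preference to the methyl ketone and forms the C10 vinyl group.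

Step 10
Reactants: 12 methyl ketone
Product: 14 alkenyl triflate, via potassium enolate 13 (not isolated)
Conditions: KN(SiMe3)2, THF, −78 °C; then PhNTf2, −78 → 0 °C
Reagents that add atoms: N-phenylbis(trifluoromethanesulfonimide), O=S(=O)(N(c1ccccc1)S(=O)(=O)C(F)(F)F)C(F)(F)F
Why: kinetic deprotonation at the methyl group (the tertiary C7–H is shielded by the C6 and C8 substituents) and O-triflation of the enolate give the terminal enol triflate C11(OTf)=C13H2.

Step 11
Reactants: 14 alkenyl triflate
Product: 15 6α-alcohol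
Conditions: NaBO3·4H2O, THF/H2O, 0 °C → rt
Reagents that add atoms: sodium perborate, O[B-]1(O)OO[B-](O)(O)OO1.[Na+].[Na+]
Why: perborate oxidation of the C–B bond (1,2-shift from boron to oxygen with retention) unveils the α C6 hydroxyl under conditions mild enough for the Si–H bond and the enol triflate.

Step 12
Reactants: 15 hydroxy triflate
Product: 16 trans-fused α-methylene-γ-butyrolactone (ring A intact)
Conditions: Pd(PPh3)4 (10 mol %), CO (1 atm), iPr2NEt, LiCl, MeCN, 60 °C
Reagents that add atoms: carbon monoxide, [C-]#[O+]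
Why: palladium-catalysed carbonylative lactonisation (oxidative addition of the alkenyl triflate to zerovalent palladium, CO insertion, capture of the acyl-palladium by the trans C6 hydroxyl) gives the methylene lactone directly, and ring closure should outrun hydride transfer from the hindered Si–H.

Step 13
Reactants: 16 lactone
Product: 17 ring-A-opened bromo acetate
Conditions: AcBr, ZnBr2 (10 mol %), CH2Cl2, 0 °C → rt
Reagents that add atoms: acetyl bromide, CC(=O)Br
Why: acylative ether cleavage, in which the ring oxygen is acetylated and bromide opens the oxonium ion by SN2 at the unhindered C3 and not at the neopentyl C14, gives the C14 acetate and the C3 bromide in one step.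

Step 14
Reactants: 17 bromo acetate
Product: 18 8α-alcohol
Conditions: KF, KHCO3, 30% H2O2, THF/MeOH, 0 °C → rt
Reagents that add atoms: hydrogen peroxide, OO
Why: Tamao oxidation of the hydrosilane (Si–H becomes Si–O/Si–F in the flask, then C8 shifts from silicon to oxygen) should give the C8 alcohol with retention.

Step 15
Reactants: 19 ethyl 2-(hydroxymethyl)prop-2-enoate
Product: 20 ethyl 2-({[tert-butyl(dimethyl)silyl]oxy}methyl)prop-2-enoate
Conditions: TBSCl, imidazole, CH2Cl2, 0 °C → rt
Reagents that add atoms: tert-butyldimethylsilyl chloride, CC(C)(C)[Si](C)(C)Cl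
Why: standard silylation of a primary allylic alcohol.

Step 16
Reactants: 20 silyl ether ester
Product: 21 2-({[tert-butyl(dimethyl)silyl]oxy}methyl)prop-2-enoic acid
Conditions: LiOH, THF/H2O, 0 °C; then 1 M HCl to pH 3
Reagents that add atoms: lithium hydroxide, [Li+].[OH-]
Why: saponification of the ethyl ester at low temperature gives the acid partner with the silyl ether intact.

Step 17
Reactants: 18 8α-alcohol; 21 acid
Product: 22 8α-ester
Conditions: DCC, DMAP (cat.), CH2Cl2, 0 °C → rt
Reagents that add atoms: none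
Why: Steglich esterification acylates the equatorial C8 hydroxyl, the only free hydroxyl in the molecule.

Step 18
Reactants: 22 bromo ester
Product: 24 aldehyde, via alkoxysulfonium tetrafluoroborate 23 (not isolated)
Conditions: AgBF4, DMSO, rt, dark; then Et3N
Reagents that add atoms: dimethyl sulfoxide, CS(C)=O
Why: silver-assisted Kornblum oxidation (bromide abstraction, O-alkylation of DMSO, base-induced fragmentation of the alkoxysulfonium ion) gives the C3 aldehyde without any peroxide or metal-oxo oxidant.

Step 19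
Reactants: 24 aldehyde
Product: 25 enal silyl ether
Conditions: (CH2O)n, iPr2NH2+ CF3CO2−, CF3CO2H (cat.), THF, 60 °C
Reagents that add atoms: formaldehyde (from paraformaldehyde), C=O
Why: an amine-salt-mediated Mannich condensation followed by β-elimination (α-methylenation of an aldehyde) installs C15, and the hindered amine should not add to the three Michael acceptors.

Step 20
Reactants: 25 enal silyl ether
Product: 26 target
Conditions: HF·pyridine, pyridine, THF, 0 °C
Reagents that add atoms: none
Why: fluoride-mediated desilylation under buffered acidic conditions should free the allylic alcohol without conjugate addition or loss of the acetate.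

**Compound list**
1 | methyl 4-oxotetrahydro-2H-pyran-3-carboxylate | COC(=O)C1COCCC1=O | starting material
2 | methyl 4-{[(trifluoromethyl)sulfonyl]oxy}-5,6-dihydro-2H-pyran-3-carboxylate | COC(=O)C1=C(OS(=O)(=O)C(F)(F)F)CCOC1 | intermediate
3 | (R)-but-3-yn-2-ol | C[C@@H](O)C#C | starting material
4 | (2R,3E)-4-(4,4,5,5-tetramethyl-1,3,2-dioxaborolan-2-yl)but-3-en-2-ol | C[C@@H](O)/C=C/B1OC(C)(C)C(C)(C)O1 | intermediate
5 | methyl 4-[(1E,3R)-3-hydroxybut-1-en-1-yl]-5,6-dihydro-2H-pyran-3-carboxylate | COC(=O)C1=C(/C=C/[C@@H](C)O)CCOC1 | intermediate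
6 | methyl 4-[(1E,3R)-3-{[ethenyl(dimethyl)silyl]oxy}but-1-en-1-yl]-5,6-dihydro-2H-pyran-3-carboxylate | COC(=O)C1=C(/C=C/[C@@H](C)O[Si](C)(C)C=C)CCOC1 | intermediate
7 | cycloadduct: cyclohexene ring B (C5=C6) fused at C5–C10 to tetrahydropyran ring A (C10–C14H2–O–C3H2–C4H2–C5) and trans-fused at C7–C8 to a 2,2-dimethyl-1,2-oxasilolane (C7–C11H(CH3)–O–SiMe2–C8); CO2Me on C10 α, C14 β, C11 on C7 β, Si on C8 α, C11 R | COC(=O)[C@@]12COCCC1=C[C@H]3[C@H](C2)[Si](C)(C)O[C@@H]3C | intermediate
8 | ring A/ring B diol (C5=C6): 10α-hydroxymethyl, 7β-[(1R)-1-hydroxyethyl], 8α-dimethylsilyl (Si–H) | OC[C@@]12COCCC1=C[C@H]([C@@H](C)O)[C@H](C2)[SiH](C)C | intermediate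
9 | tris(dihydroboryl) adduct: 6α-BH2 with H5 α, both oxygens as O–BH2 | [BH2]OC[C@@]12COCC[C@@H]1[C@@H]([BH2])[C@H]([C@@H](C)O[BH2])[C@H](C2)[SiH](C)C | intermediate
10 | 6α-pinacolboronate: H5 α (rings A/B cis-fused), 10α-CH2OH, 7β-[(1R)-1-hydroxyethyl], 8α-SiMe2H | OC[C@@]12COCC[C@@H]1[C@@H](B3OC(C)(C)C(C)(C)O3)[C@H]([C@@H](C)O)[C@H](C2)[SiH](C)C | intermediate
11 | keto aldehyde: 10α-formyl, 7β-acetyl, 6α-Bpin, 8α-SiMe2H | O=C[C@@]12COCC[C@@H]1[C@@H](B3OC(C)(C)C(C)(C)O3)[C@H](C(C)=O)[C@H](C2)[SiH](C)C | intermediate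
12 | 10α-vinyl methyl ketone: 7β-acetyl, 6α-Bpin, 8α-SiMe2H | C=C[C@@]12COCC[C@@H]1[C@@H](B3OC(C)(C)C(C)(C)O3)[C@H](C(C)=O)[C@H](C2)[SiH](C)C | intermediate
13 | potassium enolate of 12 (C11(OK)=C13H2) | C=C[C@@]12COCC[C@@H]1[C@@H](B3OC(C)(C)C(C)(C)O3)[C@H](C(=C)[O-])[C@H](C2)[SiH](C)C.[K+] | intermediate
14 | alkenyl triflate: 7β-[1-(triflyloxy)ethenyl], 6α-Bpin, 8α-SiMe2H, 10α-vinyl | C=C[C@@]12COCC[C@@H]1[C@@H](B3OC(C)(C)C(C)(C)O3)[C@H](C(=C)OS(=O)(=O)C(F)(F)F)[C@H](C2)[SiH](C)C | intermediate
15 | 6α-alcohol: 7β-[1-(triflyloxy)ethenyl], 8α-SiMe2H, 10α-vinyl, ring A intact | C=C[C@@]12COCC[C@@H]1[C@@H](O)[C@H](C(=C)OS(=O)(=O)C(F)(F)F)[C@H](C2)[SiH](C)C | intermediate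
16 | trans-fused α-methylene-γ-butyrolactone (O on C6 α, C11 on C7 β), ring A intact, 10α-vinyl, 8α-SiMe2H | C=C[C@@]12COCC[C@@H]1[C@H]3OC(=O)C(=C)[C@@H]3[C@H](C2)[SiH](C)C | intermediate
17 | ring-A-opened lactone: 10β-CH2OAc, 10α-vinyl, 5β-(2-bromoethyl), 8α-SiMe2H | C=C[C@]1(COC(C)=O)C[C@H]([SiH](C)C)[C@H]2C(=C)C(=O)O[C@@H]2[C@H]1CCBr | intermediate
18 | 8α-alcohol: 10β-CH2OAc, 10α-vinyl, 5β-(2-bromoethyl), 6α,12-lactone | C=C[C@]1(COC(C)=O)C[C@H](O)[C@H]2C(=C)C(=O)O[C@@H]2[C@H]1CCBr | intermediate
19 | ethyl 2-(hydroxymethyl)prop-2-enoate | C=C(CO)C(=O)OCC | starting material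
20 | ethyl 2-({[tert-butyl(dimethyl)silyl]oxy}methyl)prop-2-enoate | C=C(CO[Si](C)(C)C(C)(C)C)C(=O)OCC | intermediate
21 | 2-({[tert-butyl(dimethyl)silyl]oxy}methyl)prop-2-enoic acid | C=C(CO[Si](C)(C)C(C)(C)C)C(=O)O | intermediate
22 | 8α-ester of 18 with acid 21 (5β-(2-bromoethyl)) | C=C[C@]1(COC(C)=O)C[C@H](OC(=O)C(=C)CO[Si](C)(C)C(C)(C)C)[C@H]2C(=C)C(=O)O[C@@H]2[C@H]1CCBr | intermediate
23 | alkoxysulfonium tetrafluoroborate (C3–O–SMe2+) | C=C[C@]1(COC(C)=O)C[C@H](OC(=O)C(=C)CO[Si](C)(C)C(C)(C)C)[C@H]2C(=C)C(=O)O[C@@H]2[C@H]1CCO[S+](C)C.F[B-](F)(F)F | intermediate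
24 | aldehyde: 5β-(2-oxoethyl) | C=C[C@]1(COC(C)=O)C[C@H](OC(=O)C(=C)CO[Si](C)(C)C(C)(C)C)[C@H]2C(=C)C(=O)O[C@@H]2[C@H]1CC=O | intermediate
25 | enal: 5β-(3-oxoprop-1-en-2-yl), side-chain TBS ether | C=C[C@]1(COC(C)=O)C[C@H](OC(=O)C(=C)CO[Si](C)(C)C(C)(C)C)[C@H]2C(=C)C(=O)O[C@@H]2[C@H]1C(=C)C=O | intermediate
26 | target: 10α-vinyl, 10β-CH2OAc, 5β-(3-oxoprop-1-en-2-yl), trans 6α,12-lactone with 11(13)-methylene, 8α-O-[2-(hydroxymethyl)acryloyl] | C=C[C@]1(COC(C)=O)C[C@H](OC(=O)C(=C)CO)[C@H]2C(=C)C(=O)O[C@@H]2[C@H]1C(=C)C=O | target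

**Count and risks**
Total: 20 steps. Longest linear sequence: 17 steps (1, 3–14, 17–20).

Step 5. The cycloaddition at the fully substituted, ester-conjugated diene terminus may be too slow, so that desilylation or decomposition wins; the ring fusion may also come out partly cis. Fallback, from 6 back to 8: the ester is reduced first with iBu2AlH (CH2Cl2, −78 °C) to the allylic alcohol {4-[(1E,3R)-3-{[ethenyl(dimethyl)silyl]oxy}but-1-en-1-yl]-5,6-dihydro-2H-pyran-3-yl}methanol F1, whose diene loses no ester conjugation on cyclisation. Heating F1 in toluene at about 150 °C, below the onset of a [1,5]-hydrogen shift from the now present inside CH2 group, should give the hydroxymethyl cycloadduct F2, and LiAlH4 opens its Si–O bond to 8.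

Step 13. Hydrogen bromide or bromide may add to the methylene lactone or the vinyl group, the Si–H bond may be halogenated, or the hindered six-membered ether may resist cleavage. Fallback, from 14 back to 17: the cleavage is moved ahead of the lactonisation, to a stage without a Michael acceptor. AcBr/ZnBr2 on 14 gives the ring-A-opened boronate triflate F3. Brief NaBO3·4H2O oxidation at 0 °C, kept short so that the new C6 hydroxyl does not displace the C3 bromide, gives the 6α-alcohol F4. Carbonylative lactonisation (Pd(PPh3)4, CO, iPr2NEt, LiCl, MeCN) then gives 17.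

Step 14. Hydroperoxide, methoxide or fluoride may add to the methylene lactone, and the basic peroxide may remove the acetate or substitute the bromide. Fallback, from 17 back to 18: a two-stage Fleming-type oxidation in which no peroxide anion is present. Ph3C+ BF4− (CH2Cl2, 0 °C) abstracts the silicon hydride to give the fluorosilane F5, and mCPBA with KF in DMF oxidises its C8–Si bond with retention to 18.

**Further compounds**
F1 | step 5 | {4-[(1E,3R)-3-{[ethenyl(dimethyl)silyl]oxy}but-1-en-1-yl]-5,6-dihydro-2H-pyran-3-yl}methanol | OCC1=C(/C=C/[C@@H](C)O[Si](C)(C)C=C)CCOC1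
F2 | step 5 | hydroxymethyl cycloadduct (as 7 with 10α-CH2OH in place of CO2Me) | OC[C@@]12COCCC1=C[C@H]3[C@H](C2)[Si](C)(C)O[C@@H]3C
F3 | step 13 | ring-A-opened boronate triflate: 10β-CH2OAc, 10α-vinyl, 5β-(2-bromoethyl), 6α-Bpin, 7β-[1-(triflyloxy)ethenyl], 8α-SiMe2H | C=C[C@]1(COC(C)=O)C[C@H]([SiH](C)C)[C@@H](C(=C)OS(=O)(=O)C(F)(F)F)[C@H](B2OC(C)(C)C(C)(C)O2)[C@H]1CCBr
F4 | step 13 | 6α-alcohol of F3 | C=C[C@]1(COC(C)=O)C[C@H]([SiH](C)C)[C@@H](C(=C)OS(=O)(=O)C(F)(F)F)[C@H](O)[C@H]1CCBr
F5 | step 14 | fluorosilane: as 17 with 8α-SiMe2F | C=C[C@]1(COC(C)=O)C[C@H]([Si](C)(C)F)[C@H]2C(=C)C(=O)O[C@@H]2[C@H]1CCBr
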